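A small charge of G, the limiting reagent, should be booked in full, so open a ledger in G units with one column for Z and one for the rest.

| flask | G | temperature | remark | time |
|---|---|---|---|---|
| south-east | 0.70 M | 55 °C | run made earlier |  |
| south | 1.1 M | 80 °C | run made earlier |  |
| ash | 0.50 M | 60 °C |  | 20 min |
| elm | 0.50 M | 100 °C |  | 6.0 min |

- south-east (time / min: Z / %): 1.50: 1.3; 3.00: 2.7; 5.00: 3.5; 6.00: 3.5; 8.00: 4.8; 10.0: 5.2; 12.0: 5.2
- south (time / min: Z / %): 0.250: 4.2; 0.667: 9.3; 1.00: 11.5; 2.00: 17.9; 3.00: 21.0; 4.00: 24.2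

(readings scatter by 0.3 percentage points)

- the flask that ends with the higher amount of Z, in percent of the G charged, or "neither" when 2 percentage points or less lies between them (ash / elm / neither)
- final Z, as a percentage of the G charged, in ash
- final Z, as a percentage of the G charged, in elm

- percent here means G units held: one Q counts as two
- what is said of Z includes L
- L is a solid; its amount is given per volume of the solution
- what may be going on: L <-> Z; G <-> J; G <-> Z; 2 G -> Q; G <-> D

1. Book Z as read: the south-east run ends at 5.2 % and the south run at 24.2 %, L included.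

2. Book the rest, the fraction left as G, D, J and Q, none of it read: 94.8 % in south-east and 75.8 % in south.

3. Divide Z by the rest: 0.0549 in south-east and 0.319 in south.

4. Take the slope of the logarithm of that ratio against reciprocal temperature, an apparent enthalpy of 67.9 kJ mol⁻¹. Treat it as rough, since it also carries the difference in charge and south was still rising at its last reading.

5. Extend the line to elm: 1.10, the Z odds, Z over the rest at the end. My own figures are then 52.4 % for elm and, from odds of 0.0797, 7.38 % for ash.

6. The forecast names elm, with 8.5 % for ash, above my figure, and 52 % for elm, reached by shading: “Side products would probably lower elm”.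

The flask gives elm: ash 12.9 %, elm 53.6 %.

    L ⇌ Z, rate k1*(cs1 - [Z]) while solid is left; crystals form when [Z] > cs1 (solubility = 0.210 M, k = 0.0770 s⁻¹)
    G ⇌ J (K = 1.00, k = 0.0240 s⁻¹, Ea = 97.0 kJ mol⁻¹, ΔH = −27.0 kJ mol⁻¹)
    G ⇌ Z (K = 1.40, k = 5.80 × 10⁻⁴ s⁻¹, Ea = 110 kJ mol⁻¹, ΔH = 33.0 kJ mol⁻¹)
    2 G → Q (k = 0.00340 M⁻¹ s⁻¹, Ea = 65.0 kJ mol⁻¹)
    G ⇌ D (K = 1.20, k = 0.00470 s⁻¹, Ea = 84.0 kJ mol⁻¹, ΔH = −31.0 kJ mol⁻¹)
    (constants at 60 °C)

Close the elm ledger at 6.00 min: Z 53.6 %, against G 7.70 %, D 2.78 %, J 2.71 % and Q 33.2 %, the largest entry of the rest. The elm odds stand at 1.16 beside the 1.10 carried forward, and the ash odds at 0.148 beside 0.0797. Elm ends above ash mainly because of its temperature: with the temperature difference to ash taken away, elm ends at 6.46 % Z. In the neighbour flask, elm charged at 0.20 M, Q is less, at 19.5 %, and the Z odds stand at 1.53.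

The numbers in the tables stem from a simulated flask with made-up constants; scatter was added.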